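The trap is to read the excess as a fixed property of a single-handed catalyst. Each substrate feeds its own product, so the end state we expect is equal products and zero excess, and the excess at a given time is a race under kinetic control. So we ask how far along a common clock each flask stands.

in all of them: left-handed substrate 20 mM; right-handed substrate 20 mM; gas 4.3 mM (held)
- red: free catalyst 0.27 mM; run made earlier
- teal: free catalyst 0.32 mM; run made earlier
- north: free catalyst 0.50 mM; time 80 min
- south-west: free catalyst 0.25 mM; time 80 min

| run | time / min | left-handed product / % | right-handed product / % | left-handed substrate / % |
|---|---|---|---|---|
| red | 15.0 | 18.2 | 3.5 | 30.6 |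
| red | 30.0 | 33.2 | 6.8 | 18.0 |
| red | 50.0 | 45.8 | 13.9 | 5.4 |
| red | 60.0 | 46.5 | 18.4 | 4.2 |
| red | 80.0 | 49.3 | 26.3 | 1.5 |
| teal | 6.00 | 9.7 | 0 | 40.2 |
| teal | 12.0 | 17.1 | 2.0 | 34.9 |
| teal | 25.0 | 30.7 | 5.8 | 18.3 |
| teal | 40.0 | 41.5 | 11.2 | 7.6 |
| teal | 80.0 | 47.5 | 29.6 | 0.4 |

(readings scatter by 1 percentage point)

- free catalyst is single-handed; left-handed substrate and right-handed substrate are mirror images of each other, charged as a racemate, each of them at the stated concentration
- at the start none of the gas is in solution
- an excess is the difference of the two amounts in percent of their sum
- an excess is below zero if the other one leads

- which one finishes higher in excess of left-handed product over right-handed product in the product ("neither" within 2 percentage points) (north / south-west / neither)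
- excess of left-handed product over right-handed product in the product at the end, north
- excess of left-handed product over right-handed product in the product at the end, south-west

Multiply time by a flask's catalyst charge over red's. South-west's end then lies at 74.1 min and north's at 148 min. This is the red clock. The readings are roughly in line with it, though over a narrow span of charges: teal's excess at 47.4 min on this clock is 57.5%, and red's at 50.0 min is 53.4%.

Now the ladder. First on the ladder is the left-handed substrate, with a time constant read from red of 20.2 min. Next is the right-handed substrate: its product at teal's end, at 94.8 min on the clock, gives 106 min as a reading, an average that treats the whole run as one decay, longer than the left-handed one. By red's 80.0 min the left-handed substrate stands at 1.5%, so the excess then follows what remains of the right-handed substrate.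

South-west ends short of that slower constant, and interpolating red's excess gives us an estimate of 34.2%. North ends beyond it and past teal's end, so the decay, with the left-handed substrate taken as wholly converted, gives us an extrapolated 14.1%.

The forecast says south-west, with north at 8% (3% to 16%) and south-west at 35% (30% to 40%): “More catalyst erodes the excess, so south-west finishes higher”. Its north lies below ours.

The flasks give south-west, with north at 11.0% and south-west at 31.9%.

    partner ⇌ dormant form (K = 10.0, k = 0.00160 /s)
    partner → decomposed reagent (k = 0.00160 /s)
    free catalyst + left-handed substrate ⇌ catalyst intermediate A (K = 1000 /M, k = 10.0 /M/s)
    partner + catalyst intermediate A → free catalyst + left-handed product (k = 69.0 /M/s)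
    gas ⇌ partner, rate k5*(csat - [partner]) (kL = 0.00450 /s)
    free catalyst + right-handed substrate ⇌ catalyst intermediate B (K = 90.0 /M, k = 450 /M/s)
    partner + catalyst intermediate B → free catalyst + right-handed product (k = 10.0 /M/s)

North and south-west part by their charge of free catalyst: south-west given north's charge ends at 11.0% instead of 31.9%. On the red clock, south-west stopped at 74.1 min and north at 148 min, either side of the right-handed average read from teal, 106 min. The neighbour of south-west charged with 1.0 mM of free catalyst stands at 296 min on the clock, where the same decay gives 3.13%, and that flask ends at 1.00%.

(The earlier runs and the new flask were generated by integration for an exercise; scatter was added.)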